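**Retrosynthetic overview**

1. Target 38 ⇐ sulfation/demethylation of bis(methyl ether) 36 ⇐ removal of the C2' carbonyl of enone 35. Locants: left decalin C1–C10, ring A = C1–C5,C10, ring B = C5–C10; linker C11–C12; right decalin C1'–C10', ring A' = C1'–C5',C10', ring B' = C5'–C10'.
2. Key disconnection: 35 ⇐ alkynyl cyclobutanone 34. Rhodium inserts the C10'≡C1' alkyne into the C2'–C5' bond of a 3,3-dimethylcyclobutanone, so ring A' grows from four to six atoms while ring B' closes in the same operation.
3. Enabling feature: in ring A' the C1'=C10' alkene ends at the ring-fusion atom C10', the gem-dimethyl C4' is next to the C5'–H fusion atom, and C2' is a plain CH2. C2'–C5' therefore map onto a cyclobutanone and C1'/C10' onto an alkyne already tied to C5' through C6'–C9'; the C2' carbonyl left behind can be deleted.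
4. 34 ⇐ SAMP-hydrazone alkylation of 3,3-dimethylcyclobutanone with iodide 28 ⇐ Eschenmoser–Tanabe opening of a temporary cyclohexenone that sets C8'/C9' ⇐ enolate alkylation (C12–C9') of silyl enol ether 19 with left-half iodide 16 ⇐ asymmetric Diels–Alder, C9 methylation, aryl addition; C4 from asymmetric allylation.
5. Ring order: ring A (starting material) → ring B (Diels–Alder) → temporary six-membered ring (made, then opened) → rings B' and A' together in the key step.

Key step: step 22

Remark on names: "Oct" stands for the (4S,8R,9R,10S)-9-(2,5-dimethoxybenzyl)-4,8,9-trimethyl-Δ5-octalin-4-yl group (target locants, C5=C6 alkene); the target is (4S,8R,9R,10S,5'R,8'S,9'R) in these locants.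

Assumption: each chiral controller is written in the enantiomer taken to give the configuration drawn ((S)-t-BuPHOX, the (S)-prolinol-derived oxazaborolidinium salt, the (R,R)-phosphoramidite, SAMP); where the sense of induction is the opposite, the mirror-image controller is used.

**Route**

Step 1
Reactants: 1 allyl 2-oxocyclohexane-1-carboxylate
Product: 2 allyl 1-methyl-2-oxocyclohexane-1-carboxylate (racemic)
Conditions: K2CO3, MeI, acetone, reflux
Reagents that add atoms: iodomethane (CI)
Why: C-alkylation of the β-keto ester enolate at its only acidic C–H gives the quaternary, still racemic, carbon that becomes C4.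

Step 2
Reactants: 2 allyl 1-methyl-2-oxocyclohexane-1-carboxylate
Product: 3 (S)-2-allyl-2-methylcyclohexan-1-one
Conditions: Pd2(dba)3 (2.5 mol %), (S)-t-BuPHOX (6 mol %), THF, 25 °C
Reagents that add atoms: none
Why: Decarboxylative Tsuji–Trost allylation: zerovalent palladium ionises the allyl ester, CO2 is lost, and the PHOX-bound allylpalladium enolate recombines on one enolate face, which sets C4.

Step 3
Reactants: 3 (S)-2-allyl-2-methylcyclohexan-1-one
Product: 4 (S)-6-allyl-6-methylcyclohex-1-en-1-yl triflate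
Conditions: Tf2O, 2,6-di-tert-butyl-4-methylpyridine, CH2Cl2, 0 °C → rt
Reagents that add atoms: triflic anhydride (O=S(=O)(OS(=O)(=O)C(F)(F)F)C(F)(F)F)
Why: Enol triflate formation by O-triflation of the ketone; only one α-carbon carries hydrogens, so a single regioisomer can form.

Step 4
Reactants: 4 (S)-6-allyl-6-methylcyclohex-1-en-1-yl triflate
Product: 6 (S)-6-(2-hydroxyethyl)-6-methylcyclohex-1-en-1-yl triflate, via aldehyde 5 (not isolated)
Conditions: OsO4 (2 mol %), NaIO4, 2,6-lutidine, dioxane/H2O, rt; then NaBH4, MeOH, 0 °C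
Reagents that add atoms: sodium periodate ([Na+].[O-]I(=O)(=O)=O)
Why: Lemieux–Johnson cleavage is selective for the electron-rich terminal alkene over the electron-poor enol triflate, and borohydride reduction of the aldehyde gives the two-carbon C11–C12 arm.

Step 5
Reactants: 6 (S)-6-(2-hydroxyethyl)-6-methylcyclohex-1-en-1-yl triflate
Product: 7 2-[(1S)-1-methyl-2-vinylcyclohex-2-en-1-yl]ethan-1-ol
Conditions: Bu3SnCH=CH2, Pd(PPh3)4 (5 mol %), LiCl, THF, reflux
Reagents that add atoms: tributyl(vinyl)stannane (C=C[Sn](CCCC)(CCCC)CCCC)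
Why: Stille coupling of the vinyl triflate installs the vinyl group and so the 1,3-diene (C10=C5–C6=C7); the free alcohol is tolerated.

Step 6
Reactants: 7 2-[(1S)-1-methyl-2-vinylcyclohex-2-en-1-yl]ethan-1-ol
Product: 8 (S)-6-[2-(benzyloxy)ethyl]-6-methyl-1-vinylcyclohex-1-ene
Conditions: NaH, BnBr, Bu4NI (cat.), THF, 0 °C → rt
Reagents that add atoms: benzyl bromide (BrCc1ccccc1)
Why: Williamson etherification protects the primary alcohol as a benzyl ether, which is removed later in the same operation as the benzylic deoxygenation (step 10).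

Step 7
Reactants: 8 (S)-6-[2-(benzyloxy)ethyl]-6-methyl-1-vinylcyclohex-1-ene; 9 (E)-but-2-enal
Product: 10 (4S,8R,10S)-4-[2-(benzyloxy)ethyl]-4,8-dimethyl-Δ5-octalin-9-carbaldehyde (formyl group trans to H-10 and to the C8 methyl)
Conditions: oxazaborolidinium triflimide from (S)-α,α-diphenylprolinol, o-tolylboronic acid and Tf2NH (20 mol %), CH2Cl2, −78 → −40 °C
Reagents that add atoms: none
Why: Lewis-acid-catalysed asymmetric Diels–Alder reaction in which the vinyl CH2 terminus (largest HOMO coefficient) pairs with the enal β-carbon (C7–C8 and C9–C10 bonds), the endo approach places the C8 methyl cis to H-10, and the chiral oxazaborolidinium shields one face of the bound enal so that C8 and C10 are set absolutely over the weak bias of C4 (the C9 centre is provisional).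

Step 8
Reactants: 10 (4S,8R,10S)-4-[2-(benzyloxy)ethyl]-4,8-dimethyl-Δ5-octalin-9-carbaldehyde
Product: 11 (4S,8R,9R,10R)-4-[2-(benzyloxy)ethyl]-4,8,9-trimethyl-Δ5-octalin-9-carbaldehyde
Conditions: KOtBu, MeI, THF, 0 °C
Reagents that add atoms: iodomethane (CI)
Why: Enolate C-methylation of the α-branched aldehyde; in the trans-like half-chair the C8 methyl is pseudoaxial, so iodomethane should add axially to the exocyclic enolate from the opposite face, which sets C9 with its methyl trans to the C8 methyl and the formyl group cis to H-10.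

Step 9
Reactants: 11 (4S,8R,9R,10R)-4-[2-(benzyloxy)ethyl]-4,8,9-trimethyl-Δ5-octalin-9-carbaldehyde; 12 2-bromo-1,4-dimethoxybenzene
Product: 14 (2,5-dimethoxyphenyl)[(4S,8R,9R,10R)-4-(2-benzyloxyethyl)-4,8,9-trimethyl-Δ5-octalin-9-yl]methanol (both carbinol epimers), via aryllithium 13 (not isolated)
Conditions: 12, n-BuLi, THF, −78 °C; then 11, −78 → 0 °C; H2O
Reagents that add atoms: none
Why: Bromine–lithium exchange followed by 1,2-addition of the aryllithium to the non-enolisable neopentyl aldehyde; the new carbinol centre is removed in step 10, so its configuration does not matter.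

Step 10
Reactants: 14 (2,5-dimethoxyphenyl)[(4S,8R,9R,10R)-4-(2-benzyloxyethyl)-4,8,9-trimethyl-Δ5-octalin-9-yl]methanol
Product: 15 2-Oct-ethan-1-ol
Conditions: Li, NH3(l)/THF, −78 → −33 °C; then NH4Cl
Reagents that add atoms: none
Why: Dissolving-metal (Birch-type) hydrogenolysis should cleave both benzylic C–O bonds, the hindered carbinol to the ArCH2 group and the benzyl ether to the free alcohol, while the isolated trisubstituted alkene and, without an alcohol cosolvent, the dimethoxyarene stay intact.

Step 11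
Reactants: 15 2-Oct-ethan-1-ol
Product: 16 Oct-CH2CH2I (left-half iodide)
Conditions: I2, PPh3, imidazole, CH2Cl2, 0 °C → rt
Reagents that add atoms: iodine (II)
Why: Appel-type iodination of the primary alcohol by SN2 displacement of the oxyphosphonium group.

Step 12
Reactants: 17 2-methylcyclohex-2-en-1-one
Product: 19 (S)-[(2,3-dimethylcyclohex-1-en-1-yl)oxy]trimethylsilane, via aluminium enolate 18 (not isolated)
Conditions: Me3Al, Cu(O2CC4H3S) (copper thiophene-2-carboxylate, 2 mol %), O,O'-(2,2'-biphenyldiyl) N,N-bis[(R)-1-phenylethyl]phosphoramidite (4 mol %), Et2O, −30 °C; then TMSOTf, −30 → 0 °C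
Reagents that add atoms: trimethylaluminium (C[Al](C)C); trimethylsilyl triflate (C[Si](C)(C)OS(=O)(=O)C(F)(F)F)
Why: Copper-catalysed asymmetric conjugate addition of a methyl group, in which the phosphoramidite complex of monovalent copper selects the enone face and sets C8', and O-silylation stores the regiodefined tetrasubstituted enolate.

Step 13
Reactants: 19 (S)-[(2,3-dimethylcyclohex-1-en-1-yl)oxy]trimethylsilane; 16 Oct-CH2CH2I
Product: 21 (2R,3S)-2,3-dimethyl-2-(2-Oct-ethyl)cyclohexan-1-one (methyl groups cis), via lithium enolate 20 (not isolated)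
Conditions: MeLi, THF, 0 °C; then HMPA, 16, −40 °C → rt
Reagents that add atoms: none
Why: Regiospecific lithium enolate generation from the silyl enol ether and SN2 alkylation; the iodide enters anti to the pseudoaxial C8' methyl, which forms the C12–C9' bond and sets the quaternary C9' with its methyl cis to the C8' methyl.

Step 14
Reactants: 21 (2R,3S)-2,3-dimethyl-2-(2-Oct-ethyl)cyclohexan-1-one
Product: 23 (5S,6R)-5,6-dimethyl-6-(2-Oct-ethyl)cyclohex-2-en-1-one, via silyl enol ether 22 (not isolated)
Conditions: LDA, TMSCl, THF, −78 °C; then Pd(OAc)2, MeCN, rt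
Reagents that add atoms: none
Why: Saegusa–Ito dehydrogenation: the silyl enol ether can form only toward C1' because C9' is quaternary, and divalent palladium acetate then gives the C1'=C6' enone of the temporary ring.

Step 15
Reactants: 23 (5S,6R)-5,6-dimethyl-6-(2-Oct-ethyl)cyclohex-2-en-1-one
Product: 24 2,3-epoxide of 23 (oxirane trans to the C5 methyl of the cyclohexanone)
Conditions: 30% H2O2, NaOH (cat.), MeOH, 0 °C
Reagents that add atoms: hydrogen peroxide (OO)
Why: Weitz–Scheffer nucleophilic epoxidation acts only on the electron-poor enone double bond and leaves the isolated C5=C6 alkene alone; hydroperoxide should add anti to the C8' methyl, but either epoxide serves the next step.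

Step 16
Reactants: 24 2,3-epoxide of 23
Product: 26 (3S,4R)-4-ethynyl-3,4-dimethyl-6-Oct-hexanal, via tosylhydrazone 25 (not isolated)
Conditions: TsNHNH2, AcOH/CH2Cl2 (1:1), −20 °C → rt
Reagents that add atoms: none
Why: Eschenmoser–Tanabe fragmentation: the epoxy tosylhydrazone opens to an alkoxy azoalkene that breaks the C1'–C6' bond with loss of N2 and sulfinate, which unveils the C10'≡C1' alkyne on the quaternary C9' and the C6' aldehyde without touching C8' or C9'.

Step 17
Reactants: 26 (3S,4R)-4-ethynyl-3,4-dimethyl-6-Oct-hexanal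
Product: 27 (3S,4R)-4-ethynyl-3,4-dimethyl-6-Oct-hexan-1-ol
Conditions: NaBH4, MeOH, 0 °C
Reagents that add atoms: none
Why: Chemoselective borohydride reduction of the aldehyde.

Step 18
Reactants: 27 (3S,4R)-4-ethynyl-3,4-dimethyl-6-Oct-hexan-1-ol
Product: 28 (3S,4R)-4-ethynyl-1-iodo-3,4-dimethyl-6-Oct-hexane
Conditions: I2, PPh3, imidazole, CH2Cl2, 0 °C → rt
Reagents that add atoms: iodine (II)
Why: Appel-type iodination of the primary alcohol; the terminal alkyne is inert.

Step 19
Reactants: 29 3,3-dimethylcyclobutan-1-one; 30 (S)-1-amino-2-(methoxymethyl)pyrrolidine (SAMP)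
Product: 31 (S)-N-(3,3-dimethylcyclobutylidene)-2-(methoxymethyl)pyrrolidin-1-amine
Conditions: neat, 60 °C, 4 Å molecular sieves
Reagents that add atoms: none
Why: Hydrazone formation by condensation; the ketone is symmetric, so no regio- or geometric isomers arise.

Step 20
Reactants: 31 (S)-N-(3,3-dimethylcyclobutylidene)-2-(methoxymethyl)pyrrolidin-1-amine; 28 (3S,4R)-4-ethynyl-1-iodo-3,4-dimethyl-6-Oct-hexane
Product: 33 SAMP hydrazone of (2R)-2-[(3S,4R)-4-ethynyl-3,4-dimethyl-6-Oct-hexyl]-3,3-dimethylcyclobutan-1-one, via lithium azaenolate 32 (not isolated)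
Conditions: 31 (2.2 equiv), LDA (2.2 equiv), THF, 0 °C; then 28, −100 °C → rt
Reagents that add atoms: none
Why: SAMP-hydrazone α-alkylation: the chelated azaenolate is alkylated by the primary iodide on the face dictated by the methoxymethylpyrrolidine, which sets C5' (R) independently of the remote C8'/C9' centres; the second equivalent of azaenolate covers the acidic alkyne C–H.

Step 21
Reactants: 33 SAMP hydrazone of the 2-alkylcyclobutanone
Product: 34 (2R)-2-[(3S,4R)-4-ethynyl-3,4-dimethyl-6-Oct-hexyl]-3,3-dimethylcyclobutan-1-one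
Conditions: saturated aqueous oxalic acid, Et2O, rt
Reagents that add atoms: water (O)
Why: Mild two-phase acid hydrolysis of the hydrazone should free the cyclobutanone without epimerising the α-stereocentre C5' and returns the auxiliary.

Step 22
Reactants: 34 (2R)-2-[(3S,4R)-4-ethynyl-3,4-dimethyl-6-Oct-hexyl]-3,3-dimethylcyclobutan-1-one
Product: 35 (5'R,8'S,9'R)-4',4',8',9'-tetramethyl-9'-(2-Oct-ethyl)-Δ1'(10')-octalin-2'-one
Conditions: [Rh(C2H4)2Cl]2 (5 mol %), P[3,5-(CF3)2C6H3]3 (20 mol %), 1,4-dioxane, 130 °C, sealed tube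
Reagents that add atoms: none
Why: Monovalent rhodium, held by the tethered alkyne, should add oxidatively into the strained C2'–C5' (acyl–CH) bond of the cyclobutanone to give a rhodacyclopentanone, the alkyne then inserts into the Rh–C5' bond, and C1'–C2' reductive elimination releases the enone, so the four-membered ring has grown by the two alkyne carbons into ring A'. The closest known reaction type is the rhodium-catalysed intramolecular carboacylation ("cut and sew") of alkynes by cyclobutanones that carry the alkyne on the α-carbon, which gives fused cyclohexenones. Ring B' closes by 6-exo-dig carbometalation (C5'–C10' bond) and ring A' by reductive elimination from the seven-membered acyl(vinyl)rhodacycle (C1'–C2' bond), that is by two-atom ring expansion. No new stereocentre is formed: C5' keeps its configuration because its Rh–C bond is made and consumed with retention, C8' and C9' are not touched, and the alkene can only arise as C1'=C10'. The step needs cleavage of the C2'–C5' bond and not of the C2'–C3' bond, and insertion ahead of decarbonylation or β-hydride loss: only the substituted side can deliver the alkyne (cleavage on the other side is reversible and unproductive), the quaternary C9' holds the alkyne close, the C4' gem-dimethyl group removes the ring β-hydrogens, and the electron-poor triarylphosphine disfavours CO extrusion.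

Step 23
Reactants: 35 (5'R,8'S,9'R)-4',4',8',9'-tetramethyl-9'-(2-Oct-ethyl)-Δ1'(10')-octalin-2'-one
Product: 36 bis(methyl ether) of the target's hydroquinone
Conditions: LiAlH4, AlCl3, Et2O, 0 °C → reflux
Reagents that add atoms: none
Why: Mixed-hydride deoxygenation of an enone to the alkene: reduction to the allylic alkoxide, ionisation to the allyl cation and hydride delivery to the less hindered secondary terminus C2' should keep the C1'=C10' double bond, as in the conversion of steroidal 4-en-3-ones into 4-enes.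

Step 24
Reactants: 36 bis(methyl ether) of the target's hydroquinone
Product: 37 hydroquinone of the target
Conditions: NaSEt, DMF, 140 °C; then aqueous HCl
Reagents that add atoms: none
Why: SN2 demethylation of both aryl methyl ethers by thiolate, a non-acidic method that leaves the two trisubstituted alkenes untouched.

Step 25
Reactants: 37 hydroquinone of the target
Product: 38 target
Conditions: SO3·pyridine, pyridine, rt; then Dowex 50 (H+ form), 0 °C
Reagents that add atoms: sulfur trioxide–pyridine complex (O=S(=O)([O-])[n+]1ccccc1)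
Why: O-sulfation of both phenols with the SO3–pyridine complex, followed by proton exchange of the pyridinium salt, should give the bis(hydrogen sulfate).

**Compound list**

1 | allyl 2-oxocyclohexane-1-carboxylate | C=CCOC(=O)C1CCCCC1=O | starting material
2 | allyl 1-methyl-2-oxocyclohexane-1-carboxylate (racemic) | C=CCOC(=O)C1(C)CCCCC1=O | intermediate
3 | (S)-2-allyl-2-methylcyclohexan-1-one | O=C1CCCC[C@@]1(C)CC=C | intermediate
4 | (S)-6-allyl-6-methylcyclohex-1-en-1-yl triflate | O=S(=O)(OC1=CCCC[C@@]1(C)CC=C)C(F)(F)F | intermediate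
5 | 2-[(1S)-1-methyl-2-(triflyloxy)cyclohex-2-en-1-yl]acetaldehyde | O=S(=O)(OC1=CCCC[C@@]1(C)CC=O)C(F)(F)F | intermediate
6 | (S)-6-(2-hydroxyethyl)-6-methylcyclohex-1-en-1-yl triflate | O=S(=O)(OC1=CCCC[C@@]1(C)CCO)C(F)(F)F | intermediate
7 | 2-[(1S)-1-methyl-2-vinylcyclohex-2-en-1-yl]ethan-1-ol | C=CC1=CCCC[C@@]1(C)CCO | intermediate
8 | (S)-6-[2-(benzyloxy)ethyl]-6-methyl-1-vinylcyclohex-1-ene | C=CC1=CCCC[C@@]1(C)CCOCc1ccccc1 | intermediate
9 | (E)-but-2-enal | C/C=C/C=O | starting material
10 | (4S,8R,10S)-4-[2-(benzyloxy)ethyl]-4,8-dimethyl-Δ5-octalin-9-carbaldehyde, CHO trans to H-10 and to the C8 methyl | C[C@@H]1CC=C2[C@@H](CCC[C@@]2(C)CCOCc3ccccc3)[C@H]1C=O | intermediate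
11 | (4S,8R,9R,10R)-4-[2-(benzyloxy)ethyl]-4,8,9-trimethyl-Δ5-octalin-9-carbaldehyde | C[C@@H]1CC=C2[C@@H](CCC[C@@]2(C)CCOCc3ccccc3)[C@]1(C)C=O | intermediate
12 | 2-bromo-1,4-dimethoxybenzene | COc1ccc(OC)c(Br)c1 | starting material
13 | (2,5-dimethoxyphenyl)lithium | [Li]c1cc(OC)ccc1OC | intermediate
14 | (2,5-dimethoxyphenyl)[(4S,8R,9R,10R)-4-(2-benzyloxyethyl)-4,8,9-trimethyl-Δ5-octalin-9-yl]methanol, both carbinol epimers | C[C@@H]1CC=C2[C@@H](CCC[C@@]2(C)CCOCc3ccccc3)[C@]1(C)C(O)c1cc(OC)ccc1OC | intermediate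
15 | 2-Oct-ethan-1-ol (left-half alcohol) | C[C@@H]1CC=C2[C@@H](CCC[C@@]2(C)CCO)[C@]1(C)Cc1cc(OC)ccc1OC | intermediate
16 | Oct-CH2CH2I (left-half iodide) | C[C@@H]1CC=C2[C@@H](CCC[C@@]2(C)CCI)[C@]1(C)Cc1cc(OC)ccc1OC | intermediate
17 | 2-methylcyclohex-2-en-1-one | CC1=CCCCC1=O | starting material
18 | dimethylaluminium (S)-2,3-dimethylcyclohex-1-en-1-olate | CC1=C(O[Al](C)C)CCC[C@@H]1C | intermediate
19 | (S)-[(2,3-dimethylcyclohex-1-en-1-yl)oxy]trimethylsilane | CC1=C(O[Si](C)(C)C)CCC[C@@H]1C | intermediate
20 | lithium (S)-2,3-dimethylcyclohex-1-en-1-olate | CC1=C(O[Li])CCC[C@@H]1C | intermediate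
21 | (2R,3S)-2,3-dimethyl-2-(2-Oct-ethyl)cyclohexan-1-one | C[C@@H]1CC=C2[C@@H](CCC[C@@]2(C)CC[C@@]2(C)C(=O)CCC[C@@H]2C)[C@]1(C)Cc1cc(OC)ccc1OC | intermediate
22 | trimethylsilyl enol ether of 21 (enol toward C1') | C[C@@H]1CC=C2[C@@H](CCC[C@@]2(C)CC[C@@]2(C)C(O[Si](C)(C)C)=CCC[C@@H]2C)[C@]1(C)Cc1cc(OC)ccc1OC | intermediate
23 | (5S,6R)-5,6-dimethyl-6-(2-Oct-ethyl)cyclohex-2-en-1-one | C[C@@H]1CC=C2[C@@H](CCC[C@@]2(C)CC[C@@]2(C)C(=O)C=CC[C@@H]2C)[C@]1(C)Cc1cc(OC)ccc1OC | intermediate
24 | 2,3-epoxide of 23, oxirane trans to the C5 methyl | C[C@@H]1CC=C2[C@@H](CCC[C@@]2(C)CC[C@@]2(C)C(=O)[C@H]3O[C@H]3C[C@@H]2C)[C@]1(C)Cc1cc(OC)ccc1OC | intermediate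
25 | tosylhydrazone of 24 | C[C@@H]1CC=C2[C@@H](CCC[C@@]2(C)CC[C@@]2(C)/C(=N/NS(=O)(=O)c3ccc(C)cc3)[C@H]3O[C@H]3C[C@@H]2C)[C@]1(C)Cc1cc(OC)ccc1OC | intermediate
26 | (3S,4R)-4-ethynyl-3,4-dimethyl-6-Oct-hexanal | C[C@@H]1CC=C2[C@@H](CCC[C@@]2(C)CC[C@@](C)(C#C)[C@@H](C)CC=O)[C@]1(C)Cc1cc(OC)ccc1OC | intermediate
27 | (3S,4R)-4-ethynyl-3,4-dimethyl-6-Oct-hexan-1-ol | C[C@@H]1CC=C2[C@@H](CCC[C@@]2(C)CC[C@@](C)(C#C)[C@@H](C)CCO)[C@]1(C)Cc1cc(OC)ccc1OC | intermediate
28 | (3S,4R)-4-ethynyl-1-iodo-3,4-dimethyl-6-Oct-hexane | C[C@@H]1CC=C2[C@@H](CCC[C@@]2(C)CC[C@@](C)(C#C)[C@@H](C)CCI)[C@]1(C)Cc1cc(OC)ccc1OC | intermediate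
29 | 3,3-dimethylcyclobutan-1-one | CC1(C)CC(=O)C1 | starting material
30 | (S)-1-amino-2-(methoxymethyl)pyrrolidine (SAMP) | COC[C@@H]1CCCN1N | starting material
31 | (S)-N-(3,3-dimethylcyclobutylidene)-2-(methoxymethyl)pyrrolidin-1-amine | COC[C@@H]1CCCN1N=C1CC(C)(C)C1 | intermediate
32 | lithium azaenolate of 31 | COC[C@@H]1CCCN1N([Li])C1=CC(C)(C)C1 | intermediate
33 | SAMP hydrazone of 34 | C[C@@H]1CC=C2[C@@H](CCC[C@@]2(C)CC[C@@](C)(C#C)[C@@H](C)CC[C@H]3/C(=N/N4CCC[C@H]4COC)CC3(C)C)[C@]1(C)Cc1cc(OC)ccc1OC | intermediate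
34 | (2R)-2-[(3S,4R)-4-ethynyl-3,4-dimethyl-6-Oct-hexyl]-3,3-dimethylcyclobutan-1-one | C[C@@H]1CC=C2[C@@H](CCC[C@@]2(C)CC[C@@](C)(C#C)[C@@H](C)CC[C@H]3C(=O)CC3(C)C)[C@]1(C)Cc1cc(OC)ccc1OC | intermediate
35 | (5'R,8'S,9'R)-4',4',8',9'-tetramethyl-9'-(2-Oct-ethyl)-Δ1'(10')-octalin-2'-one | C[C@@H]1CC=C2[C@@H](CCC[C@@]2(C)CC[C@@]2(C)C3=CC(=O)CC(C)(C)[C@H]3CC[C@@H]2C)[C@]1(C)Cc1cc(OC)ccc1OC | intermediate
36 | bis(methyl ether) of the target's hydroquinone | C[C@@H]1CC=C2[C@@H](CCC[C@@]2(C)CC[C@@]2(C)C3=CCCC(C)(C)[C@H]3CC[C@@H]2C)[C@]1(C)Cc1cc(OC)ccc1OC | intermediate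
37 | hydroquinone of the target | C[C@@H]1CC=C2[C@@H](CCC[C@@]2(C)CC[C@@]2(C)C3=CCCC(C)(C)[C@H]3CC[C@@H]2C)[C@]1(C)Cc1cc(O)ccc1O | intermediate
38 | target | C[C@@H]1CC=C2[C@@H](CCC[C@@]2(C)CC[C@@]2(C)C3=CCCC(C)(C)[C@H]3CC[C@@H]2C)[C@]1(C)Cc1cc(OS(=O)(=O)O)ccc1OS(=O)(=O)O | target

**Step count and risks**

Total step count: 25. Longest linear sequence: 23 steps (steps 1–11, 13–18, 20–25).

Steps most likely to fail, with fallbacks:

1. Step 22 (key step). The catalyst may be diverted by the terminal alkyne (oligomerisation), the acylrhodium intermediate may lose CO, β-hydride elimination toward C6' may open the ring, or insertion next to the quaternary C9' may be too slow. The fallback sets out from 21 and comes back at 35, giving up the ring expansion for a Robinson-type annulation. Ketone 21 is converted as in step 14 (LDA, TMSCl) into silyl enol ether 22, isolated this time; its α'-carbon now becomes C5'. A TiCl4-mediated Mukaiyama–Michael addition of 22 to mesityl oxide (4-methylpent-3-en-2-one) in CH2Cl2 at −78 °C should give the 1,5-diketone F1 with the quaternary C4'. KOH in MeOH should then equilibrate C5' (α to the C10' ketone; the bulky side chain prefers the equatorial position, which is the required configuration) and close ring A' by intramolecular aldol condensation to 35.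

2. Step 13. C-alkylation of the hindered tetrasubstituted enolate by an unactivated primary iodide may be slow, so that proton transfer between enolate and product, O-alkylation, or E2 elimination of the iodide takes over. The fallback sets out from 15 and 19 and comes back at 21. Oxidation of 15 with the periodinane 1,1,1-triacetoxy-1,1-dihydro-1,2-benziodoxol-3(1H)-one should give the aldehyde F2. Aldol addition of lithium enolate 20 (from 19 and MeLi) to F2 at −78 °C, with the same facial preference anti to the C8' methyl, should give the β-hydroxy ketone F3. Dehydration with methyl N-(triethylammoniosulfonyl)carbamate can only run toward C11, because C9' has no hydrogen, and should give the E-alkene F4. Diimide (TsNHNH2, NaOAc) should reduce the disubstituted C11=C12 bond in preference to the trisubstituted ring alkene and give 21.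

3. Step 7. Catalyst control may be incomplete (loss of facial, endo or regiochemical selectivity when the catalyst and the C4 centre are mismatched), and the strong Lewis acid may polymerise the diene. The fallback sets out from 8 and comes back at 10, replacing catalyst control by a covalent auxiliary. Diene 8 is combined with (R)-4-benzyl-3-[(E)-but-2-enoyl]oxazolidin-2-one and Et2AlCl in CH2Cl2 at −78 °C; the chelated imide should react endo on the face opposite to the benzyl group to give the imide F5. LiBH4 in THF/MeOH should cleave the auxiliary reductively to the primary alcohol F6, and periodinane oxidation should return aldehyde 10.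

**Further compounds**

F1 | step 22 | (2R,3S,6R)-2,3-dimethyl-6-(2-methyl-4-oxopentan-2-yl)-2-(2-Oct-ethyl)cyclohexan-1-one (1,5-diketone) | C[C@@H]1CC=C2[C@@H](CCC[C@@]2(C)CC[C@@]2(C)C(=O)[C@@H](C(C)(C)CC(C)=O)CC[C@@H]2C)[C@]1(C)Cc1cc(OC)ccc1OC
F2 | step 13 | 2-Oct-acetaldehyde | C[C@@H]1CC=C2[C@@H](CCC[C@@]2(C)CC=O)[C@]1(C)Cc1cc(OC)ccc1OC
F3 | step 13 | (2S,3S)-2-(1-hydroxy-2-Oct-ethyl)-2,3-dimethylcyclohexan-1-one (both carbinol epimers) | C[C@@H]1CC=C2[C@@H](CCC[C@@]2(C)CC(O)[C@@]2(C)C(=O)CCC[C@@H]2C)[C@]1(C)Cc1cc(OC)ccc1OC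
F4 | step 13 | (2S,3S)-2,3-dimethyl-2-[(E)-2-Oct-vinyl]cyclohexan-1-one | C[C@@H]1CC=C2[C@@H](CCC[C@@]2(C)/C=C/[C@@]2(C)C(=O)CCC[C@@H]2C)[C@]1(C)Cc1cc(OC)ccc1OC
F5 | step 7 | (R)-4-benzyl-3-{[(4S,8R,10S)-4-(2-benzyloxyethyl)-4,8-dimethyl-Δ5-octalin-9-yl]carbonyl}oxazolidin-2-one (acyl group trans to H-10) | C[C@@H]1CC=C2[C@@H](CCC[C@@]2(C)CCOCc3ccccc3)[C@H]1C(=O)N1C(=O)OC[C@H]1Cc1ccccc1
F6 | step 7 | [(4S,8R,10S)-4-(2-benzyloxyethyl)-4,8-dimethyl-Δ5-octalin-9-yl]methanol | C[C@@H]1CC=C2[C@@H](CCC[C@@]2(C)CCOCc3ccccc3)[C@H]1CO
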